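**Retrosynthetic overview**
1. Glomelliferic acid ⇒ a depside aldehyde whose ring A ketone is masked as a 1,3-dithiane; one buffered chlorite operation turns CHO into CO2H and the dithiane into C=O.
2. Depside ester C–O ⇒ dithiane-masked ring A acid + ring B phenol-aldehyde (formylated olivetol).
3. Dithiane acid ⇒ 8-hydroxy-6-methoxy-3-propylisocoumarin by ring-opening thioketalisation (the free keto acid cannot be activated without closing back to the isocoumarin).
4. Key C–C bond (ring A C6–CH2) ⇒ ortho C–H bond of 4-methoxysalicylic acid + butanoyl sulfoxonium ylide; the ketone α-carbon reacts as an electrophile (α-oxo carbene, an enolonium equivalent) with the aryl–rhodium carbon.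
5. Rings: both benzene rings are bought. The pyranone ring forms in the key step, is exchanged for the dithiane ring in the next step, and the dithiane is opened in the last step.

Assumption: the target has no stereocentre (it is achiral), so no stereocontrol is needed and the SMILES carry no stereodescriptors.

**Step 1**
Reactants: 1 trimethylsulfoxonium iodide; 2 butanoyl chloride
Product: 4 1-[dimethyl(oxo)-λ6-sulfanylidene]pentan-2-one, via dimethylsulfoxonium methylide 3 (not isolated)
Conditions: 1 (3.0 equiv), KOtBu (3.0 equiv), THF, reflux, 2 h; then 2 (1.0 equiv), 0 °C → rt, 2 h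
Reagents that add atoms: none
Why: C-acylation of the Corey–Chaykovsky methylide by the acid chloride, with a second equivalent of methylide removing the newly acidic α-proton, gives the bench-stable keto sulfoxonium ylide.

**Step 2**
Reactants: 5 2-hydroxy-4-methoxybenzoic acid; 4 1-[dimethyl(oxo)-λ6-sulfanylidene]pentan-2-one
Product: 7 8-hydroxy-6-methoxy-3-propyl-1H-isochromen-1-one, via 2-hydroxy-4-methoxy-6-(2-oxopentyl)benzoic acid 6 (not isolated)
Conditions: 4 (1.5 equiv), [Cp*RhCl2]2 (2.5 mol %), AgSbF6 (10 mol %), NaOAc (20 mol %), (CF3)2CHOH, 80 °C, 16 h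
Reagents that add atoms: none
Why: Carboxylate-directed C–H activation by trivalent rhodium can only occur at C6, the single free ortho position, and the aryl–rhodium bond then inserts the α-oxo carbene formed from 4 on loss of DMSO, so the ketone α-carbon is joined as an electrophile to the aryl carbon; protodemetalation gives 6, which lactonises in the acidic medium (C–H acylmethylation/annulation with a sulfoxonium ylide).

**Step 3**
Reactants: 7 8-hydroxy-6-methoxy-3-propyl-1H-isochromen-1-one
Product: 8 2-hydroxy-4-methoxy-6-[(2-propyl-1,3-dithian-2-yl)methyl]benzoic acid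
Conditions: HS(CH2)3SH (3 equiv), BF3·OEt2 (30 mol %), CH2Cl2–AcOH (4:1), 0 °C → rt, 12 h; then 1 M NaOH, rt, 30 min, acidify to pH 2
Reagents that add atoms: propane-1,3-dithiol, SCCCS
Why: Proposed new method: protonation of the enol lactone at C4 lets the thiol add at C3, the carboxyl group leaves from the resulting O,S-ketal and the second thiol closes the dithiane (any thioester formed by competing attack at the lactone carbonyl is cleaved in the NaOH wash), the whole being an addition driven by the stability of the dithioketal; the closest known reaction type is BF3-promoted dithioketalisation of ketones and enol acetates (trans-thioketalisation).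

**Step 4**
Reactants: 9 5-pentylbenzene-1,3-diol (olivetol)
Product: 11 2,4-dihydroxy-6-pentylbenzaldehyde, via N-[(2,4-dihydroxy-6-pentylphenyl)methylidene]-N-methylmethanaminium chloride 10 (not isolated)
Conditions: POCl3 (1.2 equiv), DMF, 0 °C → rt, 3 h; then H2O, 50 °C, 1 h
Reagents that add atoms: N,N-dimethylformamide, CN(C)C=O; water, O
Why: Vilsmeier–Haack formylation of the resorcinol goes to the position ortho to one hydroxyl and para to the other (as with orcinol), and the iminium salt is hydrolysed on aqueous work-up.

**Step 5**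
Reactants: 8 2-hydroxy-4-methoxy-6-[(2-propyl-1,3-dithian-2-yl)methyl]benzoic acid; 11 2,4-dihydroxy-6-pentylbenzaldehyde
Product: 13 4-formyl-3-hydroxy-5-pentylphenyl 2-hydroxy-4-methoxy-6-[(2-propyl-1,3-dithian-2-yl)methyl]benzoate, via 2-hydroxy-4-methoxy-6-[(2-propyl-1,3-dithian-2-yl)methyl]benzoic trifluoroacetic anhydride 12 (not isolated)
Conditions: 8 (1.0 equiv), 11 (1.0 equiv), (CF3CO)2O (4 equiv), toluene, rt, 3 h; H2O work-up
Reagents that add atoms: none
Why: Mixed-anhydride esterification: the hindered, electron-rich acid is activated as its acyl trifluoroacetate and acylates the 4-OH of 11, because the ortho-hydroxyls of both partners are hydrogen-bonded to their carbonyl groups, while the dithiane stops the ketone from closing onto the activated carboxyl.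

**Step 6**
Reactants: 13 4-formyl-3-hydroxy-5-pentylphenyl 2-hydroxy-4-methoxy-6-[(2-propyl-1,3-dithian-2-yl)methyl]benzoate
Product: 14 glomelliferic acid, 2-hydroxy-4-{[2-hydroxy-4-methoxy-6-(2-oxopentyl)benzoyl]oxy}-6-pentylbenzoic acid
Conditions: NaClO2 (8 equiv), NaH2PO4 (8 equiv), 2-methyl-2-butene (30 equiv), t-BuOH–THF–H2O (2:2:1), 0 °C → rt, 6 h
Reagents that add atoms: sodium chlorite, [Na+].[O-]Cl=O; water, O
Why: Lindgren–Pinnick oxidation converts the aldehyde to the acid while the same buffered chlorite oxidises the dithiane sulfur so that it hydrolyses to the ketone (oxidative dithiane cleavage), at about pH 4 where the depside ester is stable and with 2-methyl-2-butene scavenging HOCl to protect the phenolic rings.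

**Compound list**
1 | trimethylsulfoxonium iodide | C[S+](C)(C)=O.[I-] | starting material
2 | butanoyl chloride | CCCC(Cl)=O | starting material
3 | dimethylsulfoxonium methylide | C=S(C)(C)=O | intermediate (not isolated)
4 | 1-[dimethyl(oxo)-λ6-sulfanylidene]pentan-2-one | CCCC(=O)C=S(C)(C)=O | intermediate
5 | 2-hydroxy-4-methoxybenzoic acid | COc1ccc(C(=O)O)c(O)c1 | starting material
6 | 2-hydroxy-4-methoxy-6-(2-oxopentyl)benzoic acid | CCCC(=O)Cc1cc(OC)cc(O)c1C(=O)O | intermediate (not isolated)
7 | 8-hydroxy-6-methoxy-3-propyl-1H-isochromen-1-one | CCCC1=Cc2cc(OC)cc(O)c2C(=O)O1 | intermediate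
8 | 2-hydroxy-4-methoxy-6-[(2-propyl-1,3-dithian-2-yl)methyl]benzoic acid | CCCC1(Cc2cc(OC)cc(O)c2C(=O)O)SCCCS1 | intermediate
9 | 5-pentylbenzene-1,3-diol (olivetol) | CCCCCc1cc(O)cc(O)c1 | starting material
10 | N-[(2,4-dihydroxy-6-pentylphenyl)methylidene]-N-methylmethanaminium chloride | CCCCCc1cc(O)cc(O)c1C=[N+](C)C.[Cl-] | intermediate (not isolated)
11 | 2,4-dihydroxy-6-pentylbenzaldehyde | CCCCCc1cc(O)cc(O)c1C=O | intermediate
12 | 2-hydroxy-4-methoxy-6-[(2-propyl-1,3-dithian-2-yl)methyl]benzoic trifluoroacetic anhydride | CCCC1(Cc2cc(OC)cc(O)c2C(=O)OC(=O)C(F)(F)F)SCCCS1 | intermediate (not isolated)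
13 | 4-formyl-3-hydroxy-5-pentylphenyl 2-hydroxy-4-methoxy-6-[(2-propyl-1,3-dithian-2-yl)methyl]benzoate | CCCCCc1cc(OC(=O)c2c(O)cc(OC)cc2CC2(CCC)SCCCS2)cc(O)c1C=O | intermediate
14 | glomelliferic acid | CCCCCc1cc(OC(=O)c2c(O)cc(OC)cc2CC(=O)CCC)cc(O)c1C(=O)O | target

**Totals**
Total step count: 6. Longest linear sequence: 5 (steps 1, 2, 3, 5, 6).

**Three steps most likely to fail, with fallbacks**

Step 2. The free salicylic hydroxyl may divert the rhodium carbene (O–H insertion) or the electron-rich acid may decarboxylate. The fallback sets out from ylide 4 and masks the phenol as a methyl ether. The same coupling is run on commercial 2,4-dimethoxybenzoic acid F1 ([Cp*RhCl2]2, AgSbF6, NaOAc, (CF3)2CHOH, 80 °C). It passes through 2,4-dimethoxy-6-(2-oxopentyl)benzoic acid F2, which is not isolated, and closes to 6,8-dimethoxy-3-propyl-1H-isochromen-1-one F3. BCl3 (CH2Cl2, −78 → 0 °C) then cleaves only the methyl ether peri to the lactone carbonyl, by chelation, and the route is rejoined at 7.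

Step 3. The isocoumarin may be inert to acid and dithiol, or may lose its aryl methyl ether under the Lewis acid. The fallback sets out from 7 and opens the lactone with base instead: KOH in aqueous MeOH at 50 °C, then cold acidification to pH 3, gives keto acid 6, this time isolated. Ordinary ketone thioketalisation (propane-1,3-dithiol, catalytic Zn(OTf)2, CH2Cl2, 0 °C) then gives 8, where the route is rejoined. No compound outside the list is made (F0).

Step 6. Chlorite may chlorinate or over-oxidise the phenolic rings before both functional groups are unveiled. The fallback sets out from 13 and separates the two events. Alkylative, non-oxidative hydrolysis of the dithiane (MeI, CaCO3, MeCN–H2O 9:1, 40 °C) gives 4-formyl-3-hydroxy-5-pentylphenyl 2-hydroxy-4-methoxy-6-(2-oxopentyl)benzoate F4. The aldehyde alone is then oxidised with NaClO2 and sulfamic acid (H2NSO3H) in dioxane–H2O at 0 °C, and the route is rejoined at 14.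

**Further compounds**
F1 | step 2 | 2,4-dimethoxybenzoic acid | COc1ccc(C(=O)O)c(OC)c1
F2 | step 2 | 2,4-dimethoxy-6-(2-oxopentyl)benzoic acid | CCCC(=O)Cc1cc(OC)cc(OC)c1C(=O)O
F3 | step 2 | 6,8-dimethoxy-3-propyl-1H-isochromen-1-one | CCCC1=Cc2cc(OC)cc(OC)c2C(=O)O1
F0 | step 3 | none | none
F4 | step 6 | 4-formyl-3-hydroxy-5-pentylphenyl 2-hydroxy-4-methoxy-6-(2-oxopentyl)benzoate | CCCCCc1cc(OC(=O)c2c(O)cc(OC)cc2CC(=O)CCC)cc(O)c1C=O
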